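The plan rests on cutting the C1–C6 ring bond (C1 = carbinol carbon bearing C7H2OBz, C2/C3 = acetoxy carbons, C4=C5 = alkene, C6 = benzoyloxy carbon) and reconnecting C6 to C2, i.e. an acyloin ring expansion run backwards. It exploits the cis relationship of O3 and O6 across the C4=C5 bond of the six-membered ring: with C1 excised, the remaining cyclopentene is meso. In the forward sense one chiral-Lewis-acid-mediated 1,2-shift makes the cyclohexene ring, creates C1 and fixes the absolute configuration at C3 and C6. Its precursor is a meso 1-(benzoyloxyacetyl)cyclopent-3-en-1-ol whose two cis silyloxy groups lie trans to the acyl group.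

Key step: step 7

Remark on labels: the atom labels C1–C7 defined above are kept for all six-membered intermediates; viewed with C7 on the upper (β) face of C1, O1, O3 and O6 are α and O2 is β, and the target is (1S,2S,3R,6S).

Remark on the key step (assumption): the sense of asymmetric induction in step 7 cannot be derived from precedent, so the ligand antipode that gives 14 and not its mirror image is fixed by a screen on 13; both antipodes are commercial.

Step 1
Reactants: 1 6,6-dimethylfulvene
Product: 3 meso cis-2-(propan-2-ylidene)cyclopent-4-ene-1,3-diol, via fulvene endoperoxide 2 (not isolated)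
Conditions: O2, hν (visible), rose bengal (cat.), thiourea, MeOH, −30 °C → rt
Reagents that add atoms: dioxygen, O=O
Why: Dye-sensitised singlet-oxygen [4+2] photooxygenation of the ring diene puts both new C–O bonds on one face, and thiourea reduces only the O–O bond of the labile endoperoxide as it forms, so the two carbinol centres should arise cis (meso) by construction.

Step 2
Reactants: 3 meso cis-2-(propan-2-ylidene)cyclopent-4-ene-1,3-diol
Product: 4 meso cis-3,5-bis(tert-butyldimethylsilyloxy)-4-(propan-2-ylidene)cyclopent-1-ene
Conditions: TBSCl, imidazole, DMF, rt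
Reagents that add atoms: tert-butyldimethylsilyl chloride, CC(C)(C)[Si](C)(C)Cl
Why: Imidazole-mediated silylation of two secondary allylic alcohols is routine and touches no stereocentre.

Step 3
Reactants: 4 meso cis-3,5-bis(tert-butyldimethylsilyloxy)-4-(propan-2-ylidene)cyclopent-1-ene
Product: 6 meso cis-2,5-bis(tert-butyldimethylsilyloxy)cyclopent-3-en-1-one, via primary ozonide 5 (not isolated)
Conditions: O3, CH2Cl2/MeOH, NaHCO3, −78 °C (Sudan Red 7B end point); then Me2S, −78 °C → rt
Reagents that add atoms: ozone, [O-][O+]=O
Why: Ozonolysis with reductive work-up should cleave the tetrasubstituted exocyclic alkene in preference to the ring cis-alkene when ozone is dosed to the dye end point, the acetone O-oxide fragment being trapped by methanol and reduced by Me2S, and the neutral work-up should spare the enolisable β,γ-unsaturated ketone; no stereocentre changes.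

Step 4
Reactants: 6 meso cis-2,5-bis(tert-butyldimethylsilyloxy)cyclopent-3-en-1-one; 7 ethyl vinyl ether
Product: 10 meso 1-(1-ethoxyvinyl)-2,5-bis(tert-butyldimethylsilyloxy)cyclopent-3-en-1-ol (OH cis to both silyloxy groups), via 1-ethoxyvinyllithium 8 (not isolated), via (1-ethoxyvinyl)cerium dichloride 9 (not isolated)
Conditions: t-BuLi, THF, −78 → 0 °C (7 → 8); CeCl3, THF, −78 °C; then 6, −78 °C; aq NH4Cl
Reagents that add atoms: none
Why: 1,2-Addition of an α-alkoxyvinyl organocerium (Imamoto-type acyl-anion equivalent) should outrun deprotonation of the α-silyloxy positions and occur on the face anti to both silyloxy groups, so the new C–C bond ends trans and the hydroxyl cis to them (the carbinol carbon lies on the mirror plane, so the product stays meso).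

Step 5
Reactants: 10 meso 1-(1-ethoxyvinyl)-2,5-bis(tert-butyldimethylsilyloxy)cyclopent-3-en-1-ol
Product: 11 meso 2-bromo-1-[1-hydroxy-2,5-bis(tert-butyldimethylsilyloxy)cyclopent-3-en-1-yl]ethan-1-one
Conditions: NBS, NaHCO3, THF/H2O (4:1), 0 °C
Reagents that add atoms: N-bromosuccinimide, O=C1CCC(=O)N1Br; water, O
Why: Electrophilic bromination of the electron-rich enol ether (oxocarbenium ion, capture by water, loss of ethanol) gives the α-bromomethyl ketone far faster than NBS attacks the deactivated ring alkene, and no stereocentre is involved.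

Step 6
Reactants: 11 meso 2-bromo-1-[1-hydroxy-2,5-bis(tert-butyldimethylsilyloxy)cyclopent-3-en-1-yl]ethan-1-one; 12 benzoic acid
Product: 13 meso 2-[1-hydroxy-2,5-bis(tert-butyldimethylsilyloxy)cyclopent-3-en-1-yl]-2-oxoethyl benzoate (OH cis to both silyloxy groups; acyl group trans)
Conditions: KHCO3, DMF, rt
Reagents that add atoms: none
Why: SN2 displacement of an α-halo ketone by a carboxylate (phenacyl-type ester formation) is fast, and benzoate/bicarbonate is too weakly basic to ionise the tertiary alcohol or start a ketol shift.

Step 7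
Reactants: 13 meso 2-[1-hydroxy-2,5-bis(tert-butyldimethylsilyloxy)cyclopent-3-en-1-yl]-2-oxoethyl benzoate
Product: 14 [(1S,3R,6S)-1-hydroxy-2-oxo-3,6-bis(tert-butyldimethylsilyloxy)cyclohex-4-en-1-yl]methyl benzoate (O1, O3 and O6 α; C7 β)
Conditions: Sc(OTf)3 (10 mol %), Ph-pybox (12 mol %; (S,S) or (R,R), see remark), 4 Å MS, CH2Cl2, −20 °C → rt
Reagents that add atoms: none
Why: Proposed new method: the Sc(III)–pybox cation should chelate the tertiary hydroxyl and the ketone oxygen of 13 in a five-membered ring, which eclipses the two C–O bonds and places the two ring bonds of the carbinol carbon over opposite faces of the activated carbonyl; the chiral pocket should let only the bond to the (S)-configured silyloxy carbon (the future C2–C6 bond) align with the carbonyl π* orbital, so that C6 shifts to C1 with retention while C2–O becomes C=O (acyloin, i.e. α-ketol, rearrangement); the closest known reaction types are chiral-Lewis-acid-catalysed α-ketol ring expansions of 1-acylcycloalkanols and the D-homoannulation of 17α-hydroxy-20-keto steroids, neither of which selects between enantiotopic bonds of a meso ketol. The six-membered ring is closed by ring expansion through this 1,2-carbon shift (C1 inserted between C2 and C6: C1–C6 formed, C2–C6 broken), not by cyclisation of a chain. The new stereocentre C1 is set relative to C6 by the substrate: in the chelate, with the acyl group trans to both silyloxy groups, the carbonyl oxygen becomes C1–OH cis to O6 and C7 goes to the opposite face, whereas the absolute sense, and with it the descriptors of C3 and C6, is set by the ligand. The step needs enantiotopic bond selection, which is the catalyst's task, and a chelated ketol, which the substrate secures because the bulky silyl ethers are poor donors and leave the hydroxy ketone as the only bidentate site. The carbinol carbon bears no hydrogen, so elimination cannot compete, relief of cyclopentene strain and of crowding should make the shift downhill, and the electron-poor CH2OBz group is a poor migrator, which should keep the product acyloin from rearranging further.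

Step 8
Reactants: 14 [(1S,3R,6S)-1-hydroxy-2-oxo-3,6-bis(tert-butyldimethylsilyloxy)cyclohex-4-en-1-yl]methyl benzoate
Product: 15 [1α,2β-dihydroxy-3α,6α-bis(tert-butyldimethylsilyloxy)cyclohex-4-en-1-yl]methyl benzoate
Conditions: Me4NBH(OAc)3, MeCN/AcOH (1:1), −20 °C
Reagents that add atoms: none
Why: Hydroxyl-directed triacetoxyborohydride reduction (Saksena–Evans type) binds boron to C1–OH and delivers hydride to the α-face of C2, which sets C2–OH β and trans to C1–OH, while the acidic medium avoids enolisation towards C3 and spares benzoate and silyl ethers.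

Step 9
Reactants: 15 [1α,2β-dihydroxy-3α,6α-bis(tert-butyldimethylsilyloxy)cyclohex-4-en-1-yl]methyl benzoate
Product: 16 (1α,2β,3α,6α-tetrahydroxycyclohex-4-en-1-yl)methyl benzoate
Conditions: HF·pyridine, pyridine, THF, 0 °C → rt
Reagents that add atoms: none
Why: Fluoride-mediated desilylation under buffered acidic conditions removes both silyl ethers without the benzoyl migration that basic fluoride could induce and affects no stereocentre.

Step 10
Reactants: 16 (1α,2β,3α,6α-tetrahydroxycyclohex-4-en-1-yl)methyl benzoate
Product: 17 (2β,3α-dihydroxy-1α,6α-O-isopropylidenedioxycyclohex-4-en-1-yl)methyl benzoate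
Conditions: Me2C(OMe)2, PPTS (cat.), acetone, rt
Reagents that add atoms: 2,2-dimethoxypropane, COC(C)(C)OC
Why: Thermodynamic transacetalisation selects O1/O6, the only cis-vicinal pair, for an unstrained cis-fused dioxolane (O1/O2 and O2/O3 are trans), so C2–OH and C3–OH stay free.

Step 11
Reactants: 17 (2β,3α-dihydroxy-1α,6α-O-isopropylidenedioxycyclohex-4-en-1-yl)methyl benzoate
Product: 18 (2β,3α-diacetoxy-1α,6α-O-isopropylidenedioxycyclohex-4-en-1-yl)methyl benzoate
Conditions: Ac2O, pyridine, DMAP (cat.), CH2Cl2, 0 °C → rt
Reagents that add atoms: acetic anhydride, CC(=O)OC(C)=O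
Why: DMAP-catalysed acetylation esterifies the two free secondary alcohols while O1 and O6 are locked in the acetonide.

Step 12
Reactants: 18 (2β,3α-diacetoxy-1α,6α-O-isopropylidenedioxycyclohex-4-en-1-yl)methyl benzoate
Product: 19 (2β,3α-diacetoxy-1α,6α-dihydroxycyclohex-4-en-1-yl)methyl benzoate
Conditions: TFA/H2O (9:1), CH2Cl2, 0 °C → rt
Reagents that add atoms: none
Why: Acid-catalysed acetal hydrolysis leaves the carboxylic esters intact, and a possible C7→C6 benzoyl shift would be harmless because step 13 converges on the same dibenzoate.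

Step 13
Reactants: 19 (2β,3α-diacetoxy-1α,6α-dihydroxycyclohex-4-en-1-yl)methyl benzoate
Product: 20 [(1S,2S,3R,6S)-2,3-diacetoxy-6-(benzoyloxy)-1-hydroxycyclohex-4-en-1-yl]methyl benzoate
Conditions: BzCl, pyridine, DMAP (cat.), CH2Cl2, 0 °C
Reagents that add atoms: benzoyl chloride, O=C(Cl)c1ccccc1
Why: Pyridine/DMAP benzoylation acylates the secondary allylic C6–OH while the tertiary C1–OH is inert under these conditions, which completes the target with all four stereocentres unchanged.

Compound list
1 | 6,6-dimethylfulvene | CC(C)=C1C=CC=C1 | starting material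
2 | 7-(propan-2-ylidene)-2,3-dioxabicyclo[2.2.1]hept-5-ene (fulvene endoperoxide, formed in situ) | CC(C)=C1[C@H]2C=C[C@@H]1OO2 | intermediate
3 | meso (1R,3S)-2-(propan-2-ylidene)cyclopent-4-ene-1,3-diol (hydroxyls cis) | CC(C)=C1[C@H](O)C=C[C@@H]1O | intermediate
4 | meso cis-3,5-bis(tert-butyldimethylsilyloxy)-4-(propan-2-ylidene)cyclopent-1-ene | CC(C)=C1[C@H](O[Si](C)(C)C(C)(C)C)C=C[C@@H]1O[Si](C)(C)C(C)(C)C | intermediate
5 | primary ozonide of 4 (spiro-1,2,3-trioxolane at the former exocyclic alkene, ring oxygen anti to the silyloxy groups, formed in situ) | CC1(C)OOO[C@]12[C@H](O[Si](C)(C)C(C)(C)C)C=C[C@@H]2O[Si](C)(C)C(C)(C)C | intermediate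
6 | meso (2R,5S)-2,5-bis(tert-butyldimethylsilyloxy)cyclopent-3-en-1-one | O=C1[C@H](O[Si](C)(C)C(C)(C)C)C=C[C@@H]1O[Si](C)(C)C(C)(C)C | intermediate
7 | ethyl vinyl ether | C=COCC | starting material
8 | 1-ethoxyvinyllithium (formed in situ) | [Li]C(=C)OCC | intermediate
9 | (1-ethoxyvinyl)cerium dichloride (formed in situ) | CCOC(=C)[Ce](Cl)Cl | intermediate
10 | meso 1-(1-ethoxyvinyl)-2,5-bis(tert-butyldimethylsilyloxy)cyclopent-3-en-1-ol (OH cis to both silyloxy groups) | CCOC(=C)[C@@]1(O)[C@H](O[Si](C)(C)C(C)(C)C)C=C[C@@H]1O[Si](C)(C)C(C)(C)C | intermediate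
11 | meso 2-bromo-1-[1-hydroxy-2,5-bis(tert-butyldimethylsilyloxy)cyclopent-3-en-1-yl]ethan-1-one (OH cis to both silyloxy groups) | O=C(CBr)[C@@]1(O)[C@H](O[Si](C)(C)C(C)(C)C)C=C[C@@H]1O[Si](C)(C)C(C)(C)C | intermediate
12 | benzoic acid | O=C(O)c1ccccc1 | starting material
13 | meso 2-[1-hydroxy-2,5-bis(tert-butyldimethylsilyloxy)cyclopent-3-en-1-yl]-2-oxoethyl benzoate (OH cis to both silyloxy groups, acyl trans; key-step precursor) | O=C(COC(=O)c1ccccc1)[C@@]1(O)[C@H](O[Si](C)(C)C(C)(C)C)C=C[C@@H]1O[Si](C)(C)C(C)(C)C | intermediate
14 | [(1S,3R,6S)-1-hydroxy-2-oxo-3,6-bis(tert-butyldimethylsilyloxy)cyclohex-4-en-1-yl]methyl benzoate (key-step product) | CC(C)(C)[Si](C)(C)O[C@@H]1C=C[C@H](O[Si](C)(C)C(C)(C)C)[C@@](O)(COC(=O)c2ccccc2)C1=O | intermediate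
15 | [1α,2β-dihydroxy-3α,6α-bis(tert-butyldimethylsilyloxy)cyclohex-4-en-1-yl]methyl benzoate | CC(C)(C)[Si](C)(C)O[C@@H]1C=C[C@H](O[Si](C)(C)C(C)(C)C)[C@@](O)(COC(=O)c2ccccc2)[C@H]1O | intermediate
16 | (1α,2β,3α,6α-tetrahydroxycyclohex-4-en-1-yl)methyl benzoate | O[C@@H]1C=C[C@H](O)[C@@](O)(COC(=O)c2ccccc2)[C@H]1O | intermediate
17 | (2β,3α-dihydroxy-1α,6α-O-isopropylidenedioxycyclohex-4-en-1-yl)methyl benzoate | O[C@@H]1C=C[C@@H]2OC(C)(C)O[C@]2(COC(=O)c3ccccc3)[C@H]1O | intermediate
18 | (2β,3α-diacetoxy-1α,6α-O-isopropylidenedioxycyclohex-4-en-1-yl)methyl benzoate | CC(=O)O[C@@H]1C=C[C@@H]2OC(C)(C)O[C@]2(COC(=O)c3ccccc3)[C@H]1OC(C)=O | intermediate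
19 | (2β,3α-diacetoxy-1α,6α-dihydroxycyclohex-4-en-1-yl)methyl benzoate | CC(=O)O[C@@H]1C=C[C@H](O)[C@@](O)(COC(=O)c2ccccc2)[C@H]1OC(C)=O | intermediate
20 | [(1S,2S,3R,6S)-2,3-diacetoxy-6-(benzoyloxy)-1-hydroxycyclohex-4-en-1-yl]methyl benzoate | CC(=O)O[C@@H]1C=C[C@H](OC(=O)c2ccccc2)[C@@](O)(COC(=O)c2ccccc2)[C@H]1OC(C)=O | target

Total step count: 13. Longest linear sequence: 13 steps (1 → 20).

Steps most likely to fail

Step 7. The catalyst may fail to differentiate the two enantiotopic ring bonds, or may be diverted by coordination to the benzoate. Enantiopurity may also erode through a second, degenerate 1,2-shift in the product, in which C7 moves from C1 to C2 and interconverts the two mirror-image ketones. Fallback with known chemistry: setting out from 13, the ring expansion is run without bond discrimination under an achiral chelating promoter (Al(Ot-Bu)3 in toluene, or Sc(OTf)3/2,2′-bipyridine in CH2Cl2). This is an established acyloin ring expansion of 1-acylcycloalkanols, and chelation should keep the same relative configuration. It should give 14 together with an equal amount of its mirror image, the enantiomeric ketone F1. Preparative chromatography on a chiral stationary phase separates the two, and the route is rejoined at 14.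

Step 3. Ozone may not discriminate well enough between the exocyclic and the ring alkene, leading to over-oxidation, and the β,γ-unsaturated ketone may be lost by enolisation during work-up. Fallback: setting out from 4, epoxidation with a peracid (mCPBA, NaHCO3, CH2Cl2, 0 °C), which responds far more strongly to alkyl substitution than ozone does, should give the spiro-epoxide F2 at the tetrasubstituted alkene from the face anti to the silyloxy groups. Periodic acid in aqueous THF then opens the epoxide and cleaves the glycol, releasing acetone and ketone 6, where the route is rejoined.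

Step 4. The vinyl-metal reagent may deprotonate the allylic, α-silyloxy C–H of 6, so that enolate formation and isomerisation into conjugation compete with addition; the enol ether may also hydrolyse prematurely on work-up. Fallback: setting out from 6, the much less basic ethynylmagnesium bromide (THF, −78 → 0 °C) should add anti to the silyloxy groups to give the propargylic alcohol F3. Hg(OTf)2-catalysed Markovnikov hydration (aq MeCN, rt) then gives the α-hydroxy methyl ketone F4. Its methyl group is the only enolisable position, so monobromination with phenyltrimethylammonium tribromide (THF, 0 °C) leads to bromoketone 11, where the route is rejoined.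

Further compounds
F1 | step 7 | [(1R,3S,6R)-1-hydroxy-2-oxo-3,6-bis(tert-butyldimethylsilyloxy)cyclohex-4-en-1-yl]methyl benzoate (mirror image of 14) | CC(C)(C)[Si](C)(C)O[C@H]1C=C[C@@H](O[Si](C)(C)C(C)(C)C)[C@](O)(COC(=O)c2ccccc2)C1=O
F2 | step 3 | meso 2,2-dimethyl-4,7-bis(tert-butyldimethylsilyloxy)-1-oxaspiro[2.4]hept-5-ene (epoxide oxygen anti to the silyloxy groups) | CC1(C)O[C@]12[C@H](O[Si](C)(C)C(C)(C)C)C=C[C@@H]2O[Si](C)(C)C(C)(C)C
F3 | step 4 | meso 1-ethynyl-2,5-bis(tert-butyldimethylsilyloxy)cyclopent-3-en-1-ol (OH cis to both silyloxy groups) | C#C[C@@]1(O)[C@H](O[Si](C)(C)C(C)(C)C)C=C[C@@H]1O[Si](C)(C)C(C)(C)C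
F4 | step 4 | meso 1-[1-hydroxy-2,5-bis(tert-butyldimethylsilyloxy)cyclopent-3-en-1-yl]ethan-1-one (OH cis to both silyloxy groups) | CC(=O)[C@@]1(O)[C@H](O[Si](C)(C)C(C)(C)C)C=C[C@@H]1O[Si](C)(C)C(C)(C)C
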